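**Assumption:** the SMILES has no stereocentre and no E/Z-stereogenic alkene (both olefins end in CMe2). The C2–C1' axis is not expected to be configurationally stable. The target is therefore achiral, "the single enantiomer" is the compound itself, and no step creates or needs to control a stereocentre.

## Retrosynthetic overview
1. The target comes from global removal of four MOM ethers in the last step.
2. The pyranone C ring is the only ring built, and it is built last. One Rh-catalysed oxidative aldehyde C–H/O–H annulation of an A-ring salicylaldehyde with an internal aryl/prenyl alkyne (a 1,4-enyne) forms both C4–C3 and O1–C2. The 3-prenyl group arrives inside the alkyne, so no chalcone, β-diketone or 3-haloflavone is needed.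
3. The enyne comes from a one-pot twofold prenylation of a C,C-dianion: the aryl C3'–Li flanked by two oxygens, plus the lithium acetylide. Both prenyl groups go in from one flask.
4. The aryl acetylene comes from Sonogashira coupling of the iodide made by iodinating bis-MOM methoxyhydroquinone para to OMe. Rings A and B are purchased.

## Route

**Step 1**
Reactants: 1, 2,4,6-trihydroxybenzaldehyde
Product: 2, 2-hydroxy-4,6-bis(methoxymethoxy)benzaldehyde
Conditions: MOMCl (2.1 equiv), i-Pr2NEt (2.5 equiv), CH2Cl2, 0 °C → rt
Reagents that add atoms: chloromethyl methyl ether (MOMCl), COCCl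
Why: In this phenol O-alkylation (MOM protection), the 4-OH and one ortho-OH react, while the last ortho-OH is deactivated by its hydrogen bond to the CHO and remains as the free phenol that later directs rhodium.

**Step 2**
Reactants: 3, methoxyhydroquinone (2-methoxybenzene-1,4-diol)
Product: 4, 2-methoxy-1,4-bis(methoxymethoxy)benzene
Conditions: MOMCl (3 equiv), i-Pr2NEt (4 equiv), CH2Cl2, 0 °C → rt, N2
Reagents that add atoms: MOMCl, COCCl
Why: This is exhaustive MOM protection, and MOM is chosen because it directs ortho-metalation strongly, survives n-BuLi, Pd/Cu and Rh/Cu, and is removed together with the A-ring MOM groups.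

**Step 3**
Reactants: 4
Product: 5, 1-iodo-4-methoxy-2,5-bis(methoxymethoxy)benzene
Conditions: NIS (1.05 equiv), MeCN, 0 °C → rt, dark
Reagents that add atoms: N-iodosuccinimide, O=C1CCC(=O)N1I
Why: Electrophilic aromatic iodination of a 1,2,4-trioxygenated benzene goes to the carbon para to the OMe and ortho to an OMOM (as 1,2,4-trimethoxybenzene gives the 5-halide), and acid-free NIS leaves the acetals intact.

**Step 4**
Reactants: 5; 6, trimethylsilylacetylene
Product: 7, {[4-methoxy-2,5-bis(methoxymethoxy)phenyl]ethynyl}trimethylsilane
Conditions: PdCl2(PPh3)2 (2 mol %), CuI (4 mol %), Et3N/THF, 40 °C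
Reagents that add atoms: trimethylsilylacetylene, C#C[Si](C)(C)C
Why: In this Sonogashira coupling the iodide makes up for the electron-rich, ortho-alkoxy ring, and the conditions do not affect MOM ethers.

**Step 5**
Reactants: 7
Product: 8, 1-ethynyl-4-methoxy-2,5-bis(methoxymethoxy)benzene
Conditions: K2CO3, MeOH, rt
Reagents that add atoms: none
Why: Base-mediated protiodesilylation cleaves the alkynyl C–Si bond, and all ethers are inert to it.

**Step 6** (both prenyl groups in one pot)
Reactants: 8; 9, prenyl bromide (1-bromo-3-methylbut-2-ene)
Product: 10, 4-methoxy-2,5-bis(methoxymethoxy)-1-(5-methylhex-4-en-1-yn-1-yl)-3-(3-methylbut-2-en-1-yl)benzene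
Conditions: n-BuLi (2.3 equiv), THF, −78 → 0 °C, 1.5 h; prenyl bromide (3 equiv), −78 → 0 °C; then CuI (20 mol %), rt
Reagents that add atoms: prenyl bromide (two equivalents incorporated), CC(C)=CCBr
Why: Acetylide formation and then directed ortho-metalation at the only C–H flanked by two oxygens (between OMOM and OMe) give a C,C-dianion; the more basic aryllithium is alkylated first (SN2), and the acetylide couples only once Cu(I) is added (Cu-catalysed acetylide allylation, linear product), so no aryllithium remains to deprotonate the acidic skipped-enyne CH2.

**Step 7** (key step, C-ring formation)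
Reactants: 2 (1.2 equiv); 10
Product: 11, 5,7-bis(methoxymethoxy)-2-[4-methoxy-2,5-bis(methoxymethoxy)-3-(3-methylbut-2-en-1-yl)phenyl]-3-(3-methylbut-2-en-1-yl)-4H-chromen-4-one
Conditions: [RhCl(cod)]2 (2.5 mol %), 1,2,3,4-tetraphenylcyclopentadiene (10 mol %), Cu(OAc)2 (2.2 equiv), o-xylene, 120 °C, N2
Reagents that add atoms: none (2 and 10 combine with loss of 2 H to Cu(II))
Why: In this Rh(III)-catalysed oxidative salicylaldehyde C–H/alkyne annulation (Miura–Satoh-type chromone synthesis), the phenoxide-directed acyl-rhodacycle inserts the alkyne with Rh on the aryl-bearing carbon (favoured by size, benzylic stabilisation and possible 2'-OMOM chelation), C–O reductive elimination then places aryl at C2 and prenyl at C3, and the hindered trisubstituted olefins do not compete with the alkyne; the reaction class is known for aryl/alkyl alkynes and the 1,4-enyne partner is the untested element.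

**Step 8**
Reactants: 11
Product: 12, heteroartonin A (5,7,2',5'-tetrahydroxy-4'-methoxy-3,3'-diprenylflavone)
Conditions: 3 M aq HCl, degassed MeOH/THF, 45 °C, Ar, stopped at full conversion; work-up with a trace of Na2S2O4
Reagents that add atoms: none
Why: Acid-catalysed acetal solvolysis of aryl MOM ethers is the standard final step for prenylated flavonoids, since it is faster than protonation of the trisubstituted olefins under these mild conditions, and the methyl ether is untouched.

## Compound list
1 | 2,4,6-trihydroxybenzaldehyde | O=Cc1c(O)cc(O)cc1O | starting material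
2 | 2-hydroxy-4,6-bis(methoxymethoxy)benzaldehyde | O=Cc1c(O)cc(OCOC)cc1OCOC | intermediate
3 | methoxyhydroquinone | COc1cc(O)ccc1O | starting material
4 | 2-methoxy-1,4-bis(methoxymethoxy)benzene | COCOc1ccc(OCOC)c(OC)c1 | intermediate
5 | 1-iodo-4-methoxy-2,5-bis(methoxymethoxy)benzene | COCOc1cc(OC)c(OCOC)cc1I | intermediate
6 | trimethylsilylacetylene | C#C[Si](C)(C)C | starting material
7 | {[4-methoxy-2,5-bis(methoxymethoxy)phenyl]ethynyl}trimethylsilane | COCOc1cc(OC)c(OCOC)cc1C#C[Si](C)(C)C | intermediate
8 | 1-ethynyl-4-methoxy-2,5-bis(methoxymethoxy)benzene | COCOc1cc(OC)c(OCOC)cc1C#C | intermediate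
9 | prenyl bromide | CC(C)=CCBr | starting material
10 | 4-methoxy-2,5-bis(methoxymethoxy)-1-(5-methylhex-4-en-1-ynyl)-3-prenylbenzene | COCOc1c(CC=C(C)C)c(OC)c(OCOC)cc1C#CCC=C(C)C | intermediate
11 | tetra-O-MOM heteroartonin A | COCOc1cc(OCOC)c2c(c1)oc(-c1cc(OCOC)c(OC)c(CC=C(C)C)c1OCOC)c(CC=C(C)C)c2=O | intermediate
12 | heteroartonin A (achiral) | COc1c(O)cc(-c2oc3cc(O)cc(O)c3c(=O)c2CC=C(C)C)c(O)c1CC=C(C)C | target

## Summary
Total steps: 8.
Longest linear sequence: 7 (3 → 4 → 5 → 7 → 8 → 10 → 11 → 12).

**Steps most likely to fail**

1. **Step 7, Rh annulation.**
   - Risks: decarbonylation of the 6-alkoxy acyl-rhodium to give a benzofuran, base or metal isomerisation of the skipped enyne, allylic C–H activation of a prenyl group, and eroded regioselectivity.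
   - Fallback (ynone logic):
     - Stop step 6 after the aryl prenylation (no Cu, then quench) to obtain the 3-prenyl terminal alkyne.
     - Add its lithium acetylide to 2,4,6-tris(MOM-oxy)benzaldehyde and oxidise with MnO2 to the ynone.
     - Free the ortho phenol and close 6-endo with base to the 3-H flavone.
     - Install the 3-prenyl by C3-lithiation (LDA, −78 °C), Cu(I) and prenyl bromide.

2. **Step 6, dianion double prenylation.**
   - Risks: incomplete second lithiation, Wurtz or SN2' by-products, and propargylic deprotonation of the product.
   - Fallback (no dianion): lithiate and prenylate the TMS-alkyne 7 at C3 with the acetylide site masked by silicon. Then convert the C–Si bond directly to C–prenyl by fluoride/Cu(I) desilylative allylation (CsF, CuI, prenyl bromide, DMF).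

3. **Step 8, global MOM removal.**
   - Risks: acid-induced chroman formation between the 2'-OH and the 3'-prenyl, and air oxidation of the hydroquinone.
   - Fallback (quinone detour):
     - Oxidise the B-ring bis-MOM hydroquinone ether of 11 with CAN (MeCN/H2O, 0 °C) to the 2-methoxy-1,4-quinone.
     - Remove the A-ring MOM groups with HCl/MeOH while no phenol sits next to a prenyl group. Any exchange at the quinone OMe with MeOH is degenerate.
     - Reduce with Na2S2O4 to 12 under neutral conditions.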